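**Plan**

1. Retrosynthesis: (i) the four phenols are masked as methoxymethyl (MOM) ethers; (ii) the enone is cut at C(=O)–Cα and, in the same operation, at ring A C1'–C(=O), so the ketone carbon leaves as CO between a C1' aryl iodide and an (E)-alkenylboronate of ring B; (iii) the ring A C3'–CH2 bond is cut to an aryl iodide and (R)-lavandulyl iodide; (iv) lavandulol is cut at Cα–CH2(prenyl) to a senecioyl imide and prenyl bromide.
2. Enabling feature: the ketone carbon is a single carbon between two sp2 carbons (ring A C1' and the vinylic Cα), and C1' lies between the C2' and C6' oxygens. These two oxygens direct lithiation and iodination to C1' and crowd the arylpalladium, so CO insertion precedes coupling.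
3. Forward order: side chain (auxiliary alkylation, reduction, iodide), then Negishi coupling onto C3' of ring A, iodination at C1', three-component carbonylative Suzuki–Miyaura union with the ring B boronate, and removal of all MOM groups. Both benzene rings are bought; no ring is formed.
4. Stereochemistry: the only stereocentre is set in step 2 by alkylation of the chelated Z-dienolate of an (R)-4-benzyloxazolidinone imide on the face away from the benzyl group, and it is never again next to a reacting centre. The E-alkene comes from the boron-Wittig step and is transferred with retention.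

Key step: step 11

Remark: ring A is the trioxygenated ring (C1' ketone, C2' OH, C3' lavandulyl, C4' OH, C6' OMe) and ring B the 2,4-dihydroxyphenyl ring; lavandulyl = 5-methyl-2-(prop-1-en-2-yl)hex-4-en-1-yl. The (S) descriptor of the target belongs to the (R)-lavandulol series: the spatial arrangement is unchanged, only the CIP rank of CH2–aryl against isopropenyl differs from that of CH2–OH or CH2–I.

**Route**

Step 1
Reactants: 1 (4R)-4-benzyl-1,3-oxazolidin-2-one; 2 3-methylbut-2-enoyl chloride
Product: 4 (4R)-4-benzyl-3-(3-methylbut-2-enoyl)-1,3-oxazolidin-2-one, via lithium oxazolidinide 3 (not isolated)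
Conditions: n-BuLi, THF, −78 °C; then 2, −78 → 0 °C
Reagents that add atoms: none
Why: N-acylation of the lithiated oxazolidinone by the acid chloride (standard auxiliary acylation) should proceed cleanly at low temperature, where ketene formation and deconjugation of the senecioyl unit are avoided.

Step 2
Reactants: 4 (4R)-4-benzyl-3-(3-methylbut-2-enoyl)-1,3-oxazolidin-2-one; 5 1-bromo-3-methylbut-2-ene (prenyl bromide)
Product: 7 (4R)-4-benzyl-3-[(2R)-5-methyl-2-(prop-1-en-2-yl)hex-4-enoyl]-1,3-oxazolidin-2-one, via sodium dienolate 6 (not isolated)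
Conditions: NaN(SiMe3)2, THF, −78 °C; then 5, −78 → −40 °C; NH4Cl quench at −40 °C
Reagents that add atoms: none
Why: Evans-type asymmetric alkylation in its deconjugative form: γ-deprotonation of the s-cis enoyl imide should give the sodium-chelated Z-dienolate, which is alkylated at Cα on the face opposite the benzyl group, setting the (2R) centre and moving the alkene into the isopropenyl position.

Step 3
Reactants: 7 (4R)-4-benzyl-3-[(2R)-5-methyl-2-(prop-1-en-2-yl)hex-4-enoyl]-1,3-oxazolidin-2-one
Product: 8 (R)-lavandulol [(2R)-5-methyl-2-(prop-1-en-2-yl)hex-4-en-1-ol]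
Conditions: LiBH4, H2O (1 equiv), Et2O, 0 °C; aqueous NaOH work-up
Reagents that add atoms: none
Why: Reductive cleavage of the N-acyl oxazolidinone by LiBH4 attacks the exocyclic carbonyl selectively and should release the primary alcohol without base-mediated epimerisation of the allylic α-centre, with the auxiliary recovered.

Step 4
Reactants: 8 (R)-lavandulol
Product: 9 (R)-lavandulyl iodide [(3R)-3-(iodomethyl)-2,6-dimethylhepta-1,5-diene]
Conditions: PPh3, I2, imidazole, CH2Cl2, 0 °C → rt
Reagents that add atoms: iodine, [I][I]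
Why: Appel-type iodination of a primary alcohol (alkoxyphosphonium formation, then SN2 by iodide at CH2) leaves the neighbouring stereocentre and both alkenes untouched.

Step 5
Reactants: 10 5-methoxybenzene-1,3-diol
Product: 11 1-methoxy-3,5-bis(methoxymethoxy)benzene
Conditions: MOMCl, i-Pr2NEt, CH2Cl2, 0 °C → rt
Reagents that add atoms: chloromethyl methyl ether (MOMCl), COCCl
Why: Williamson-type O-alkylation of both phenols with the α-chloro ether installs the MOM groups, which serve as phenol masks and as directing groups for the two lithiations.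

Step 6
Reactants: 11 1-methoxy-3,5-bis(methoxymethoxy)benzene
Product: 13 2-iodo-5-methoxy-1,3-bis(methoxymethoxy)benzene, via aryllithium 12 (not isolated)
Conditions: n-BuLi, THF, 0 °C; then I2, −78 °C → rt
Reagents that add atoms: iodine, [I][I]
Why: Directed ortho-metalation should occur at the carbon between the two MOM ethers, the stronger pair of coordinating directors compared with OMOM/OMe, and iodinolysis of the aryllithium fixes the future C3' as C–I.

Step 7
Reactants: 9 (R)-lavandulyl iodide; 13 2-iodo-5-methoxy-1,3-bis(methoxymethoxy)benzene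
Product: 15 5-methoxy-1,3-bis(methoxymethoxy)-2-[(2S)-5-methyl-2-(prop-1-en-2-yl)hex-4-en-1-yl]benzene, via lavandulylzinc iodide 14 (not isolated)
Conditions: 9, Zn dust, LiCl, THF, 40 °C; then 13, Pd(OAc)2 (3 mol %), SPhos (2-dicyclohexylphosphino-2',6'-dimethoxybiphenyl, 6 mol %), THF, 50 °C
Reagents that add atoms: none
Why: Negishi coupling of a primary alkylzinc iodide with a doubly ortho-alkoxylated aryl iodide is well served by the bulky biarylphosphine, which makes reductive elimination faster than β-hydride elimination; the stereocentre is β to the metal and takes no part in the reaction.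

Step 8
Reactants: 15 5-methoxy-1,3-bis(methoxymethoxy)-2-[(2S)-5-methyl-2-(prop-1-en-2-yl)hex-4-en-1-yl]benzene
Product: 17 2-iodo-1-methoxy-3,5-bis(methoxymethoxy)-4-[(2S)-5-methyl-2-(prop-1-en-2-yl)hex-4-en-1-yl]benzene, via aryllithium 16 (not isolated)
Conditions: n-BuLi, THF, 0 °C; then I2 (1.05 equiv), −78 °C; Na2S2O3 work-up
Reagents that add atoms: iodine, [I][I]
Why: Directed ortho-metalation at one of the two equivalent remaining ring positions, each flanked by OMOM and OMe, should be faster than benzylic or allylic deprotonation, and iodinolysis places iodine at the future C1'.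

Step 9
Reactants: 18 2,4-dihydroxybenzaldehyde
Product: 19 2,4-bis(methoxymethoxy)benzaldehyde
Conditions: MOMCl (3 equiv), i-Pr2NEt (4 equiv), CH2Cl2, 0 °C → reflux
Reagents that add atoms: chloromethyl methyl ether (MOMCl), COCCl
Why: MOM protection (Williamson-type O-alkylation) with excess reagent and gentle heating should also alkylate the hydrogen-bonded ortho-phenol, so that ring B cannot later close onto the alkene or the ketone.

Step 10
Reactants: 19 2,4-bis(methoxymethoxy)benzaldehyde; 20 bis[(pinacolato)boryl]methane
Product: 22 2-{(E)-2-[2,4-bis(methoxymethoxy)phenyl]ethenyl}-4,4,5,5-tetramethyl-1,3,2-dioxaborolane, via lithiated diborylmethane 21 (not isolated)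
Conditions: 20, lithium 2,2,6,6-tetramethylpiperidide, THF, 0 °C; then 19, −78 °C → rt
Reagents that add atoms: none
Why: Boron-Wittig olefination: the α-diboryl carbanion adds to the aldehyde and syn-elimination of the boron–oxygen pair should give the trans-alkenylboronate with the E geometry needed for the enone.

Step 11
Reactants: 17 2-iodo-1-methoxy-3,5-bis(methoxymethoxy)-4-[(2S)-5-methyl-2-(prop-1-en-2-yl)hex-4-en-1-yl]benzene; 22 2-{(E)-2-[2,4-bis(methoxymethoxy)phenyl]ethenyl}-4,4,5,5-tetramethyl-1,3,2-dioxaborolane; 23 carbon monoxide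
Product: 24 (E)-3-[2,4-bis(methoxymethoxy)phenyl]-1-{6-methoxy-2,4-bis(methoxymethoxy)-3-[(2S)-5-methyl-2-(prop-1-en-2-yl)hex-4-en-1-yl]phenyl}prop-2-en-1-one
Conditions: PdCl2(IPr)(3-chloropyridine) (3 mol %; IPr = 1,3-bis(2,6-diisopropylphenyl)imidazol-2-ylidene), Cs2CO3 (3 equiv), CO (1 atm), chlorobenzene, 80 °C
Reagents that add atoms: none
Why: Carbonylative Suzuki–Miyaura three-component coupling: zerovalent palladium carrying the carbene ligand inserts into the C1'–I bond of 17, CO inserts to give the aroylpalladium iodide, the carbonate-activated alkenylboronate 22 transfers its alkenyl group, and reductive elimination from the acyl(alkenyl)palladium forms the C(=O)–Cα bond. The closest known reaction type is the carbonylative Suzuki–Miyaura ketone synthesis from di-ortho-substituted aryl iodides under palladium–carbene catalysis, with alkenylboron partners giving enones within the same class. No ring is closed and no stereocentre is formed; the E geometry of the enone is inherited from 22 because transmetalation and reductive elimination are stereoretentive. The selectivity needed is CO insertion before transmetalation (ketone and not the stilbene of direct coupling), and the substrate secures it: C1' is flanked by the C2' OMOM and C6' OMe groups, which slow transmetalation at the crowded arylpalladium while the small CO still inserts, and the electron-rich aryl group migrates readily to CO. The lavandulyl alkenes are unactivated, 1,1-di- and trisubstituted and meta to the reacting carbon, so neither aryl- nor acylpalladation of them should compete, and all four phenols are masked so that no aryl ester can form by phenoxide capture of the acylpalladium.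

Step 12
Reactants: 24 (E)-3-[2,4-bis(methoxymethoxy)phenyl]-1-{6-methoxy-2,4-bis(methoxymethoxy)-3-[(2S)-5-methyl-2-(prop-1-en-2-yl)hex-4-en-1-yl]phenyl}prop-2-en-1-one
Product: 26 (E)-1-{2,4-dihydroxy-6-methoxy-3-[(2S)-5-methyl-2-(prop-1-en-2-yl)hex-4-en-1-yl]phenyl}-3-(2,4-dihydroxyphenyl)prop-2-en-1-one, via tetrakis(trimethylsilyl) ether 25 (not isolated)
Conditions: Me3SiOTf (8 equiv), 2,2'-bipyridyl (12 equiv), CH3CN, 0 °C → rt; then H2O, rt
Reagents that add atoms: none
Why: Non-protic cleavage of aromatic MOM ethers by silyl triflate and 2,2'-bipyridyl (acetal exchange to the aryl trimethylsilyl ethers with the methoxymethyl unit captured on bipyridyl, then hydrolysis) avoids the free Brønsted acid that would close the C2' phenol onto the enone, add a ring A phenol to the isopropenyl group or condense the ring B ortho-phenol with the ketone; the aryl methyl ether and both alkenes should be inert.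

**Compound list**

1 | (4R)-4-benzyl-1,3-oxazolidin-2-one | O=C1N[C@H](Cc2ccccc2)CO1 | starting material
2 | 3-methylbut-2-enoyl chloride | CC(C)=CC(=O)Cl | starting material
3 | lithium salt of 1 (formed in situ) | [Li]N1[C@H](Cc2ccccc2)COC1=O | intermediate
4 | (4R)-4-benzyl-3-(3-methylbut-2-enoyl)-1,3-oxazolidin-2-one | CC(C)=CC(=O)N1[C@H](Cc2ccccc2)COC1=O | intermediate
5 | 1-bromo-3-methylbut-2-ene | CC(C)=CCBr | starting material
6 | sodium Z-dienolate of 4 (formed in situ) | C=C(C)/C=C(\[O-])N1[C@H](Cc2ccccc2)COC1=O.[Na+] | intermediate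
7 | (4R)-4-benzyl-3-[(2R)-5-methyl-2-(prop-1-en-2-yl)hex-4-enoyl]-1,3-oxazolidin-2-one | C=C(C)[C@@H](CC=C(C)C)C(=O)N1[C@H](Cc2ccccc2)COC1=O | intermediate
8 | (R)-lavandulol, (2R)-5-methyl-2-(prop-1-en-2-yl)hex-4-en-1-ol | C=C(C)[C@@H](CC=C(C)C)CO | intermediate
9 | (R)-lavandulyl iodide, (3R)-3-(iodomethyl)-2,6-dimethylhepta-1,5-diene | C=C(C)[C@@H](CC=C(C)C)CI | intermediate
10 | 5-methoxybenzene-1,3-diol | COc1cc(O)cc(O)c1 | starting material
11 | 1-methoxy-3,5-bis(methoxymethoxy)benzene | COCOc1cc(OC)cc(OCOC)c1 | intermediate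
12 | [4-methoxy-2,6-bis(methoxymethoxy)phenyl]lithium (formed in situ) | [Li]c1c(OCOC)cc(OC)cc1OCOC | intermediate
13 | 2-iodo-5-methoxy-1,3-bis(methoxymethoxy)benzene | COCOc1cc(OC)cc(OCOC)c1I | intermediate
14 | (R)-lavandulylzinc iodide (formed in situ) | C=C(C)[C@@H](CC=C(C)C)C[Zn]I | intermediate
15 | 5-methoxy-1,3-bis(methoxymethoxy)-2-[(2S)-5-methyl-2-(prop-1-en-2-yl)hex-4-en-1-yl]benzene | C=C(C)[C@@H](CC=C(C)C)Cc1c(OCOC)cc(OC)cc1OCOC | intermediate
16 | aryllithium from 15, lithiated between OMOM and OMe (formed in situ) | C=C(C)[C@@H](CC=C(C)C)Cc1c(OCOC)cc(OC)c([Li])c1OCOC | intermediate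
17 | 2-iodo-1-methoxy-3,5-bis(methoxymethoxy)-4-[(2S)-5-methyl-2-(prop-1-en-2-yl)hex-4-en-1-yl]benzene | C=C(C)[C@@H](CC=C(C)C)Cc1c(OCOC)cc(OC)c(I)c1OCOC | intermediate
18 | 2,4-dihydroxybenzaldehyde | O=Cc1ccc(O)cc1O | starting material
19 | 2,4-bis(methoxymethoxy)benzaldehyde | O=Cc1ccc(OCOC)cc1OCOC | intermediate
20 | bis[(pinacolato)boryl]methane | CC1(C)OB(CB2OC(C)(C)C(C)(C)O2)OC1(C)C | starting material
21 | lithiated bis[(pinacolato)boryl]methane (formed in situ) | [Li]C(B1OC(C)(C)C(C)(C)O1)B1OC(C)(C)C(C)(C)O1 | intermediate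
22 | 2-{(E)-2-[2,4-bis(methoxymethoxy)phenyl]ethenyl}-4,4,5,5-tetramethyl-1,3,2-dioxaborolane | CC1(C)OB(/C=C/c2ccc(OCOC)cc2OCOC)OC1(C)C | intermediate
23 | carbon monoxide | [C-]#[O+] | starting material
24 | (E)-3-[2,4-bis(methoxymethoxy)phenyl]-1-{6-methoxy-2,4-bis(methoxymethoxy)-3-[(2S)-5-methyl-2-(prop-1-en-2-yl)hex-4-en-1-yl]phenyl}prop-2-en-1-one | C=C(C)[C@@H](CC=C(C)C)Cc1c(OCOC)cc(OC)c(C(=O)/C=C/c2ccc(OCOC)cc2OCOC)c1OCOC | intermediate
25 | tetrakis(trimethylsilyl) ether of 26 (formed in situ) | C=C(C)[C@@H](CC=C(C)C)Cc1c(O[Si](C)(C)C)cc(OC)c(C(=O)/C=C/c2ccc(O[Si](C)(C)C)cc2O[Si](C)(C)C)c1O[Si](C)(C)C | intermediate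
26 | (E)-1-{2,4-dihydroxy-6-methoxy-3-[(2S)-5-methyl-2-(prop-1-en-2-yl)hex-4-en-1-yl]phenyl}-3-(2,4-dihydroxyphenyl)prop-2-en-1-one | C=C(C)[C@@H](CC=C(C)C)Cc1c(O)cc(OC)c(C(=O)/C=C/c2ccc(O)cc2O)c1O | target

**Step count**

Total: 12 steps. Longest linear sequence: 8 steps (1, 2, 3, 4, 7, 8, 11, 12).

**Steps most likely to fail**

Step 11. Transmetalation of the pinacol boronate to the crowded aroylpalladium may be slow, so that protodeboronation, capture of the acylpalladium by adventitious water or direct non-carbonylative coupling takes over. The fallback builds the enone by aldol condensation. It sets out from 15, which is lithiated as in step 8 to aryllithium 16 and trapped with N-methoxy-N-methylacetamide (THF, −78 → 0 °C) to give the methyl ketone 1-{6-methoxy-2,4-bis(methoxymethoxy)-3-[(2S)-5-methyl-2-(prop-1-en-2-yl)hex-4-en-1-yl]phenyl}ethan-1-one F1. Claisen–Schmidt condensation of this ketone with aldehyde 19 (KOH, EtOH, rt) should form the Cα=Cβ bond with E geometry, and the route is rejoined at 24.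

Step 7. β-Hydride elimination from the alkylpalladium intermediate would lose the side chain as a diene and, on re-insertion, erode the stereocentre; oxidative addition into the doubly ortho-alkoxylated C–I bond may also be slow. The fallback reverses the polarity and avoids alkylpalladium species. It sets out from 11, which is lithiated as in step 6 to aryllithium 12 and transmetalated with MgBr2·OEt2 to [4-methoxy-2,6-bis(methoxymethoxy)phenyl]magnesium bromide F2. Copper-catalysed alkylation of this Grignard reagent with iodide 9 (Li2CuCl4 catalyst, THF, −20 °C → rt; substitution at the primary carbon) comes back to the route at 15.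

Step 12. The unmasked polyphenol may cyclise under the Lewis-acidic conditions (C2' phenol onto the enone, a ring A phenol onto the isopropenyl group, the ring B ortho-phenol onto the ketone), or cleavage of four acetals may stall. The fallback removes the acetals before the enone exists and finishes with fluoride.
- Ring A: from 17, methanolysis (HCl in MeOH, rt) gives 4-iodo-5-methoxy-2-[(2S)-5-methyl-2-(prop-1-en-2-yl)hex-4-en-1-yl]benzene-1,3-diol F3, which is silylated (t-BuMe2SiOTf, 2,6-lutidine, CH2Cl2) to the bis(tert-butyldimethylsilyl) ether of the iodoresorcinol F4.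
- Ring B: 18 is silylated (t-BuMe2SiCl, imidazole, DMF) to 2,4-bis(tert-butyldimethylsilyloxy)benzaldehyde F5, which the boron-Wittig reaction with 20 (via 21) converts into the (E)-alkenylboronate 2-{(E)-2-[2,4-bis(tert-butyldimethylsilyloxy)phenyl]ethenyl}-4,4,5,5-tetramethyl-1,3,2-dioxaborolane F6.
- Union and release: carbonylative coupling of F4, F6 and 23 under the conditions of step 11 gives the tetrakis(tert-butyldimethylsilyl) ether of the target F7, and desilylation with HF·pyridine buffered with pyridine (THF, 0 °C) returns to the route at 26.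

Further compounds
F1 | step 11 | 1-{6-methoxy-2,4-bis(methoxymethoxy)-3-[(2S)-5-methyl-2-(prop-1-en-2-yl)hex-4-en-1-yl]phenyl}ethan-1-one | C=C(C)[C@@H](CC=C(C)C)Cc1c(OCOC)cc(OC)c(C(C)=O)c1OCOC
F2 | step 7 | [4-methoxy-2,6-bis(methoxymethoxy)phenyl]magnesium bromide | COCOc1cc(OC)cc(OCOC)c1[Mg]Br
F3 | step 12 | 4-iodo-5-methoxy-2-[(2S)-5-methyl-2-(prop-1-en-2-yl)hex-4-en-1-yl]benzene-1,3-diol | C=C(C)[C@@H](CC=C(C)C)Cc1c(O)cc(OC)c(I)c1O
F4 | step 12 | bis(tert-butyldimethylsilyl) ether of F3 | C=C(C)[C@@H](CC=C(C)C)Cc1c(O[Si](C)(C)C(C)(C)C)cc(OC)c(I)c1O[Si](C)(C)C(C)(C)C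
F5 | step 12 | 2,4-bis(tert-butyldimethylsilyloxy)benzaldehyde | O=Cc1ccc(O[Si](C)(C)C(C)(C)C)cc1O[Si](C)(C)C(C)(C)C
F6 | step 12 | 2-{(E)-2-[2,4-bis(tert-butyldimethylsilyloxy)phenyl]ethenyl}-4,4,5,5-tetramethyl-1,3,2-dioxaborolane | CC1(C)OB(/C=C/c2ccc(O[Si](C)(C)C(C)(C)C)cc2O[Si](C)(C)C(C)(C)C)OC1(C)C
F7 | step 12 | tetrakis(tert-butyldimethylsilyl) ether of 26 | C=C(C)[C@@H](CC=C(C)C)Cc1c(O[Si](C)(C)C(C)(C)C)cc(OC)c(C(=O)/C=C/c2ccc(O[Si](C)(C)C(C)(C)C)cc2O[Si](C)(C)C(C)(C)C)c1O[Si](C)(C)C(C)(C)C
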